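All runs are calculated from invented constants.

**Main step.** I start with the easy step: Q takes up X and gives D, and while nothing else happens the share of D in D plus E stays whole.

| flask | Q | X | temperature | remark | time |
|---|---|---|---|---|---|
| theta | 0.20 M | 2 equiv | 10 °C | run made earlier |  |
| alpha | 0.20 M | 1.3 equiv | 25 °C | run made earlier |  |
| delta | 0.20 M | 3 equiv | 10 °C | run made earlier |  |
| south | 0.20 M | 2.00 equiv (fed, over 25 h) | 25 °C | all else is in the flask from the start; the feed brings no volume worth counting | 30 h |
| north-west | 0.20 M | 2.00 equiv (fed, over 6.0 h) | 25 °C | all else is in the flask from the start; the feed brings no volume worth counting | 30 h |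
| north-east | 0.20 M (fed, over 25 h) | 2.00 equiv | 25 °C | all else is in the flask from the start; the feed brings no volume worth counting | 30 h |
| north | 0.20 M | 2.00 equiv (fed, over 25 h) |  | the addition at −5 °C, then warmed to 25 °C; the feed brings no volume worth counting | 30 h |

- theta (time / h: D / %, E / %): 4.00: 1.2, 0; 12.0: 6.1, 0; 20.0: 8.0, 0; 30.0: 10.7, 1.3; 48.0: 17.3, 1.7; 60.0: 20.9, 1.4
- alpha (time / h: D / %, E / %): 1.33: 1.7, 0.6; 4.00: 6.6, 0; 6.00: 9.4, 0.3; 10.0: 12.1, 0; 15.0: 12.0, 1.5; 20.0: 15.6, 2.5
- delta (time / h: D / %, E / %): 6.00: 5.9, 1.2; 12.0: 8.9, 0.8; 20.0: 13.0, 1.0; 25.0: 15.5, 0; 30.0: 16.8, 0.4; 40.0: 22.0, 2.2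

(scatter of a reading: 1 percentage point)

* which flask leads in share of D in D plus E ("all alike" within 1.5 percentage points) (south / north-west / north-east / north / all alike)
* share of D in D plus E at the end, south
* share of D in D plus E at the end, north-west
* share of D in D plus E at the end, north-east
* share of D in D plus E at the end, north

- the analysis behind the earlier runs scatters by 1 percentage point, standard deviation

**Second step.** D also takes up X and gives E. At a given X each step is pseudo-first-order in its own substrate, so both run on one clock. I call this clock the exposure τ, the concentration of X summed over the hours, and I count X at its full charge as fed. While little Q has reacted, E/D grows in step with τ, so E/D = bτ. Alpha ends at 20.0 h with E 2.5 % and D 15.6 %, which gives b, the growth of E/D per unit of exposure: 0.0308 /M/h. It is a loose reading, since E carries a scatter of 1 percentage point.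

**The rest.** Exposure comes to 7.00 M·h in south and 10.8 M·h in north-west. In north-east, I count X at full charge from the start while Q arrives over time, so early Q sees long exposure and late Q short. Weighting by the D each portion makes gives 8.19 M·h. For temperature, D per exposure early in alpha, at 6.00 h, over that in theta, at 12.0 h, reads 4.74. I divide by this ratio twice for the feed at −5 °C and take it for both steps, which gives north 2.22 M·h.

**My reckoning.** Share = 1/(1 + bτ) gives south 82.3 %, north-west 75.0 %, north-east 79.8 % and north 93.6 %, so north leads.

**The forecast.** The forecast also names north, with 87.5 % for south, 84 % for north-west, 89.5 % for north-east and 94 % for north, holding that “Share therefore depends mainly on conversion”; it puts north-east above south, where I put south above north-east.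

**The result.** The flasks give south 89.8 %, north-west 83.7 %, north-east 87.6 % and north 96.6 %, so north leads.

    Q + X → D (k = 0.0790 /M/h, Ea = 79.0 kJ/mol)
    X + D → E (k = 0.0300 /M/h, Ea = 83.0 kJ/mol)
    D ⇌ Z (K = 1.90, k = 0.110 /h, Ea = 104 kJ/mol, ΔH = −28.0 kJ/mol)
    (constants at 25 °C)

**The neighbour.** Read from north's result, b becomes 0.0157 /M/h, lower than the alpha reading, and with it south reckons to 90.1 % against 89.8 %. The neighbour is north with 0.80 M of Q and the same equivalents, so its X and its exposure scale with Q, to 8.89 M·h. The same b then gives a share of 87.8 %, and that flask gives 87.6 %.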